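Take the flat end of the summer run before turning any setting.

common to all: starting material 0.25 M; partner 0.625 M

| flask | temperature | remark | time |
|---|---|---|---|
| summer | 90 °C | the very flask that is asked about, followed so far |  |
| dusk | 85 °C | run made earlier |  |
| flask | 90 °C |  | 8.0 d |

| summer: time / d | summer: target / % | dusk: time / d | dusk: target / % |
|---|---|---|---|
| 0.833 | 28.9 | 0.833 | 14.0 |
| 1.67 | 53.6 | 1.67 | 37.2 |
| 3.00 | 68.2 | 3.00 | 59.6 |
| 4.00 | 71.5 | 4.00 | 67.5 |
| 5.00 | 71.8 | 5.00 | 71.2 |
| 6.00 | 71.2 | 6.00 | 73.1 |

(scatter of a reading: 0.5 percentage points)

- north: at 8.0 d take out 90% of the target then present, then wait 8.0 d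
- south-west: at 8.0 d add partner, 100% of the amount charged, then wait 8.0 d
- north-west: change nothing and wait 8.0 d more
- south: at 8.0 d raise the temperature by 10 K, then wait 8.0 d

- target that was removed still counts
- additions bring no volume worth counting

- target, in percent of the starting material first charged, at 8.0 d
- which option adds most target ("none" when 2 percentage points or less is all one gets) (north / south-west / north-west / south / none)
- target present, with what was taken out counted in, in percent of the starting material first charged, after north-west
- target present, with what was taken out counted in, in percent of the starting material first charged, after south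

1. The summer flask reads 71.5%, 71.8% and 71.2% from 4.00 d on. These differ by 0.6 percentage points at most, against a scatter of 0.5 points, so I read a plateau of 71.5% and commit to it for 8.0 d.

2. That leaves 28.5% of the charge outside target, or 0.399 parts per part of target. I call this fraction outside target over fraction in target the loss ratio, a selectivity factor turned upside down.

3. My bet, which these readings cannot prove, is that the reaction has stopped and the gap is a second branch, not an equilibrium. Waiting then adds nothing.

4. Taking out target, north, pulls nothing forward on this bet.

5. Adding partner, south-west, finds nothing to react with on this bet.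

6. The dusk run ends on a smaller ratio than the summer run, 0.368, but heat at 8.0 d has no reaction left to redirect on this bet. So I answer none.

7. The forecast differs from me. It gives 71%, north, 70.7% after north-west and 66.5% after south, on this ground: “I favour equilibrium, with about 28% still present as starting material.”

8. The flask gives 71.9% and the answer none. The gains are 0 points for north, 0 points for south-west, 0 points for north-west and 0 points for south. It stands at 71.9% after north-west and 71.9% after south.

    starting material → open intermediate (k = 2.01 × 10⁻⁴ s⁻¹, Ea = 125 kJ mol⁻¹)
    partner → second intermediate (k = 1.04 × 10⁻⁵ s⁻¹, Ea = 127 kJ mol⁻¹)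
    open intermediate + second intermediate → target (k = 3.84 × 10⁻⁵ L mol⁻¹ s⁻¹, Ea = 75.0 kJ mol⁻¹)
    2 open intermediate → homo product (k = 1.37 × 10⁻⁵ L mol⁻¹ s⁻¹, Ea = 110 kJ mol⁻¹)
    starting material ⇌ dormant form (K = 0.653, k = 7.41 × 10⁻⁵ s⁻¹, Ea = 124 kJ mol⁻¹, ΔH = −69.0 kJ mol⁻¹)
    (constants at 90 °C)

At 0.771 d the flask's starting material has a half-life of 0.96 h by its step to open intermediate, and partner has a longer one, 0.77 d, by its step to second intermediate. At 8.00 d the flask holds 0% starting material and 28.1% homo product. With partner held, I scale the loss ratio by the charge, 0.400 of this one, which gives 0.159 and so 86.3% target. The neighbour flask with 0.10 M of starting material holds 86.9% target.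

The numbers in the tables come from a simulation for substances that don't exist; the scatter is artificial.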